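**Retrosynthetic overview**

1. Feature: in each chroman half the pyran oxygen O1 sits on aromatic carbon C8a (para to the bridge carbon C6), while C4a–C4–C3–C2 is an all-carbon chain. C8a can therefore first carry the carbonyl carbon of an indan-1-one fused across C4a–C8a, and that carbonyl carbon is the future C2.
2. Target 19 ⇐ 18 (four O-methyl groups removed) ⇐ 16 (C8 acylation of both rings with 17) ⇐ 15 (pyran closure on the C8a hydroxyl) ⇐ 14 (MeMgBr opens both lactones).
3. 14 ⇐ 13: double Baeyer–Villiger oxidation; the aryl carbon shifts from the ketone carbon to oxygen, which makes both O1–C8a bonds and both six-membered oxygen rings.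
4. 13 ⇐ 12 (Friedel–Crafts ring closure) ⇐ 9 (Doebner homologation of both aldehydes with 10, then hydrogenation) ⇐ 7 (formylation) ⇐ 6 (ionic deoxygenation) ⇐ two molecules of 1 + one of 2 (double arylation of the ester).
5. Ring order: the benzene rings are bought and joined at the bridge first; then the two cyclopentanone rings (step 6), their expansion to the two lactone rings (step 7), and opening and reclosure of these as the two 2,2-dimethylpyran rings (steps 8 and 9).

Key step: step 7

Remark on the chemistry: the bridge carbon bears two identical aryl groups, so the target has no stereocentre and the route needs no stereocontrol. Because the molecule is a symmetrical dimer, steps 1, 4 and 10 each consume two molecules of one building block per molecule of product; the second molecule is entered on the line "Reagents that add atoms". Locants: chroman numbering (O1, C2–C4, C4a, C5–C8, C8a) for 14–19, indan-1-one numbering for 13, and the numbering of the compound names for 6–12.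

**Route**

Step 1
Reactants: 1 1,3-dimethoxybenzene; 2 methyl 6-methylheptanoate
Product: 6 1,1-bis(2,6-dimethoxyphenyl)-6-methylheptan-1-ol, via aryllithium 3 (not isolated), via arylcerium dichloride 4 (not isolated), via monoaryl ketone 5 (not isolated)
Conditions: 1 (2.4 equiv in all), n-BuLi (2.4 equiv), THF, 0 °C to rt; anhydrous CeCl3 (2.4 equiv), THF, −78 °C; then 2 (1 equiv), −78 °C to rt; aq. NH4Cl
Reagents that add atoms: second equivalent of 1,3-dimethoxybenzene COc1cccc(OC)c1
Why: Directed ortho-metalation lithiates C2 between the two methoxy groups, and two molecules of the derived organocerium reagent 4, nucleophilic but only weakly basic, should add to one molecule of the ester (acyl substitution to ketone 5, then 1,2-addition) instead of enolising the hindered ketone.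

Step 2
Reactants: 6 1,1-bis(2,6-dimethoxyphenyl)-6-methylheptan-1-ol
Product: 7 1,1-bis(2,6-dimethoxyphenyl)-6-methylheptane
Conditions: Et3SiH, CF3CO2H, CH2Cl2, 0 °C to rt
Reagents that add atoms: none
Why: Ionic hydrogenation, in which the tertiary alcohol ionises in CF3CO2H to a carbenium ion stabilised by two 2,6-dimethoxyphenyl rings, Et3SiH transfers hydride to it, and any alkene formed by proton loss is reprotonated to the same ion.

Step 3
Reactants: 7 1,1-bis(2,6-dimethoxyphenyl)-6-methylheptane
Product: 9 3,3'-(6-methylheptane-1,1-diyl)bis(2,4-dimethoxybenzaldehyde), via bis-iminium dichloride 8 (not isolated)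
Conditions: POCl3, DMF, 80 °C; then aq. NaOAc, rt
Reagents that add atoms: N,N-dimethylformamide CN(C)C=O; water O
Why: Vilsmeier–Haack formylation should enter each ring once at the carbon ortho to one methoxy group and para to the other (C3 and C5 of a ring are equivalent), because the iminium group of 8 deactivates its own ring against a second attack and the weakly acidic medium spares the bridge.

Step 4
Reactants: 9 3,3'-(6-methylheptane-1,1-diyl)bis(2,4-dimethoxybenzaldehyde); 10 malonic acid
Product: 11 (2E,2'E)-3,3'-[(6-methylheptane-1,1-diyl)bis(2,4-dimethoxy-3,1-phenylene)]bis(prop-2-enoic acid)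
Conditions: 10 (5 equiv in all), pyridine, piperidine (cat.), 100 °C
Reagents that add atoms: second equivalent of malonic acid OC(=O)CC(=O)O
Why: Knoevenagel condensation in the Doebner modification, one molecule of malonic acid per aldehyde group with decarboxylation in hot pyridine, should give both (E)-cinnamic acids, and the alkene geometry is of no consequence because step 5 removes it.

Step 5
Reactants: 11 the bis(E-cinnamic acid)
Product: 12 3,3'-[(6-methylheptane-1,1-diyl)bis(2,4-dimethoxy-3,1-phenylene)]dipropanoic acid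
Conditions: H2 (1 atm), 10% Pd/C, MeOH–EtOAc, rt
Reagents that add atoms: none
Why: Heterogeneous catalytic hydrogenation saturates the two conjugated C=C bonds, while aryl methyl ethers, carboxylic acids and the diarylmethine C–H are inert at room temperature and one atmosphere.

Step 6
Reactants: 12 the bis(3-arylpropanoic acid)
Product: 13 5,5'-(6-methylheptane-1,1-diyl)bis(4,6-dimethoxyindan-1-one)
Conditions: polyphosphoric acid, 70 °C, 12 added in portions; ice–water quench
Reagents that add atoms: none
Why: Intramolecular Friedel–Crafts acylation (cyclodehydration) in which the tethered acylium equivalent can reach only C6 of its ring, since the other ortho carbon bears a methoxy group, so each five-membered ketone ring forms with unambiguous regiochemistry, the para alkyl bridge compensating for the two meta methoxy groups as in the known closure of 3-(4-methoxyphenyl)propanoic acid to 6-methoxyindan-1-one.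

Step 7
Reactants: 13 5,5'-(6-methylheptane-1,1-diyl)bis(4,6-dimethoxyindan-1-one)
Product: 14 6,6'-(6-methylheptane-1,1-diyl)bis(5,7-dimethoxy-3,4-dihydro-2H-chromen-2-one)
Conditions: mCPBA (5 equiv), NaHCO3, CH2Cl2, 0 °C to rt, dark
Reagents that add atoms: 3-chloroperoxybenzoic acid OOC(=O)c1cccc(Cl)c1
Why: The peracid adds to each indanone carbonyl to give a tetrahedral peroxyhemiketal (Criegee adduct), and heterolysis of its O–O bond is coupled to a 1,2-shift of the aryl carbon C7a (the future C8a), antiperiplanar to the departing 3-chlorobenzoate, from the carbonyl carbon to oxygen. The closest known reaction type is the Baeyer–Villiger oxidation of indan-1-ones to 3,4-dihydrocoumarins. Each six-membered lactone ring arises by ring expansion, that is by insertion of one oxygen into the C1–C7a bond of the five-membered ketone ring and not by a separate cyclisation, and no stereocentre is formed. The step needs aryl in preference to CH2 migration: an sp2 carbon that can bridge through a phenonium-like transition state migrates ahead of a primary alkyl carbon, and here C7a is para to the alkyl bridge and ortho to the ring CH2, which offsets the two meta methoxy groups. It also needs the peracid to attack the carbonyl and not the arene: the ketone is meta to both methoxy groups, hence no vinylogous ester and fully electrophilic, the acyl group keeps its ring electron-poor until it has reacted, and the NaHCO3 buffer removes the acid that would promote hydroxylation of the product ring.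

Step 8
Reactants: 14 the bridged bis(5,7-dimethoxy-3,4-dihydrocoumarin)
Product: 15 4,4'-(6-methylheptane-1,1-diyl)bis[2-(3-hydroxy-3-methylbutyl)-3,5-dimethoxyphenol]
Conditions: MeMgBr (10 equiv), THF, 0 °C to rt; aq. NH4Cl
Reagents that add atoms: methylmagnesium bromide C[Mg]Br
Why: Double Grignard addition to each aryl ester, in which acyl substitution releases the C8a phenoxide and the methyl ketone so formed takes a second methyl group to give the tertiary alcohol at the future C2.

Step 9
Reactants: 15 the bis(phenol–tertiary alcohol)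
Product: 16 6,6'-(6-methylheptane-1,1-diyl)bis(5,7-dimethoxy-2,2-dimethyl-3,4-dihydro-2H-chromene)
Conditions: TsOH·H2O (cat.), toluene, 50 °C
Reagents that add atoms: none
Why: Acid-catalysed cyclodehydration through the tertiary carbocation, in which the C8a hydroxyl is the only free phenol so that six-membered O-closure fixes the pyran regiochemistry, and a catalytic amount of acid at moderate temperature should spare the electron-rich diarylmethine.

Step 10
Reactants: 16 the bridged bis(5,7-dimethoxy-2,2-dimethylchroman); 17 isobutyryl chloride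
Product: 18 1,1'-[(6-methylheptane-1,1-diyl)bis(5,7-dimethoxy-2,2-dimethyl-3,4-dihydro-2H-chromene-6,8-diyl)]bis(2-methylpropan-1-one)
Conditions: 17 (2.5 equiv in all), SnCl4 (2.5 equiv), CH2Cl2, −20 to 0 °C; aq. HCl
Reagents that add atoms: second equivalent of isobutyryl chloride CC(C)C(=O)Cl
Why: Friedel–Crafts acylation, one molecule of acid chloride per ring, at C8, the only unsubstituted ring carbon, which is ortho to O1 and to the C7 methoxy group and para to the C5 methoxy group as in the acylation of 1,3,5-trimethoxybenzene, the first acyl group deactivating its own ring and the mild Lewis acid at low temperature limiting ipso attack at C6.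

Step 11
Reactants: 18 the bis(8-isobutyryl-5,7-dimethoxychroman)
Product: 19 CNP0275635.0, 1,1'-[(6-methylheptane-1,1-diyl)bis(5,7-dihydroxy-2,2-dimethyl-3,4-dihydro-2H-chromene-6,8-diyl)]bis(2-methylpropan-1-one)
Conditions: BCl3 (excess), CH2Cl2, −78 °C to rt; then MeOH, aq. NaHCO3
Reagents that add atoms: none
Why: Lewis-acid ether cleavage in which BCl3 removes the C7 methyl ether through a six-membered boron chelate with the C8 ketone and the C5 methyl ether because its two ortho substituents twist it out of conjugation and make its oxygen basic, both known selectivities of BCl3, while the conjugated ring oxygen of the pyran should be left alone at these temperatures.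

**Compound list**

1 | 1,3-dimethoxybenzene | COc1cccc(OC)c1 | starting material
2 | methyl 6-methylheptanoate | COC(=O)CCCCC(C)C | starting material
3 | 2,6-dimethoxyphenyllithium | [Li]c1c(OC)cccc1OC | intermediate
4 | dichloro(2,6-dimethoxyphenyl)cerium | Cl[Ce](Cl)c1c(OC)cccc1OC | intermediate
5 | 1-(2,6-dimethoxyphenyl)-6-methylheptan-1-one | CC(C)CCCCC(=O)c1c(OC)cccc1OC | intermediate
6 | 1,1-bis(2,6-dimethoxyphenyl)-6-methylheptan-1-ol | CC(C)CCCCC(O)(c1c(OC)cccc1OC)c1c(OC)cccc1OC | intermediate
7 | 1,1-bis(2,6-dimethoxyphenyl)-6-methylheptane | CC(C)CCCCC(c1c(OC)cccc1OC)c1c(OC)cccc1OC | intermediate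
8 | bis(N,N-dimethyliminium) salt of dialdehyde 9, drawn as the dichloride | CC(C)CCCCC(c1c(OC)ccc(C=[N+](C)C)c1OC)c1c(OC)ccc(C=[N+](C)C)c1OC.[Cl-].[Cl-] | intermediate
9 | 3,3'-(6-methylheptane-1,1-diyl)bis(2,4-dimethoxybenzaldehyde) | CC(C)CCCCC(c1c(OC)ccc(C=O)c1OC)c1c(OC)ccc(C=O)c1OC | intermediate
10 | malonic acid | OC(=O)CC(=O)O | starting material
11 | (2E,2'E)-3,3'-[(6-methylheptane-1,1-diyl)bis(2,4-dimethoxy-3,1-phenylene)]bis(prop-2-enoic acid) | CC(C)CCCCC(c1c(OC)ccc(/C=C/C(=O)O)c1OC)c1c(OC)ccc(/C=C/C(=O)O)c1OC | intermediate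
12 | 3,3'-[(6-methylheptane-1,1-diyl)bis(2,4-dimethoxy-3,1-phenylene)]dipropanoic acid | CC(C)CCCCC(c1c(OC)ccc(CCC(=O)O)c1OC)c1c(OC)ccc(CCC(=O)O)c1OC | intermediate
13 | 5,5'-(6-methylheptane-1,1-diyl)bis(4,6-dimethoxyindan-1-one) | CC(C)CCCCC(c1c(OC)c2CCC(=O)c2cc1OC)c1c(OC)c2CCC(=O)c2cc1OC | intermediate
14 | 6,6'-(6-methylheptane-1,1-diyl)bis(5,7-dimethoxy-3,4-dihydro-2H-chromen-2-one) | CC(C)CCCCC(c1c(OC)c2CCC(=O)Oc2cc1OC)c1c(OC)c2CCC(=O)Oc2cc1OC | intermediate
15 | 4,4'-(6-methylheptane-1,1-diyl)bis[2-(3-hydroxy-3-methylbutyl)-3,5-dimethoxyphenol] | CC(C)CCCCC(c1c(OC)c(CCC(C)(C)O)c(O)cc1OC)c1c(OC)c(CCC(C)(C)O)c(O)cc1OC | intermediate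
16 | 6,6'-(6-methylheptane-1,1-diyl)bis(5,7-dimethoxy-2,2-dimethyl-3,4-dihydro-2H-chromene) | CC(C)CCCCC(c1c(OC)c2CCC(C)(C)Oc2cc1OC)c1c(OC)c2CCC(C)(C)Oc2cc1OC | intermediate
17 | isobutyryl chloride (2-methylpropanoyl chloride) | CC(C)C(=O)Cl | starting material
18 | 1,1'-[(6-methylheptane-1,1-diyl)bis(5,7-dimethoxy-2,2-dimethyl-3,4-dihydro-2H-chromene-6,8-diyl)]bis(2-methylpropan-1-one) | CC(C)CCCCC(c1c(OC)c2CCC(C)(C)Oc2c(C(=O)C(C)C)c1OC)c1c(OC)c2CCC(C)(C)Oc2c(C(=O)C(C)C)c1OC | intermediate
19 | CNP0275635.0, 1,1'-[(6-methylheptane-1,1-diyl)bis(5,7-dihydroxy-2,2-dimethyl-3,4-dihydro-2H-chromene-6,8-diyl)]bis(2-methylpropan-1-one) | CC(C)CCCCC(c1c(O)c2c(c(C(=O)C(C)C)c1O)OC(C)(C)CC2)c1c(O)c2c(c(C(=O)C(C)C)c1O)OC(C)(C)CC2 | target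

**Step count**

Total steps: 11. Longest linear sequence: 11 steps (1 and 2 to 19).

**Steps most likely to fail**

Step 7 (key step). What may go wrong: migration of the ring methylene carbon in place of the aryl carbon, electrophilic hydroxylation of the methoxy-rich ring by the peracid once its ketone has been consumed, or stalling after the first of the two oxidations. Fallback: the oxygen is placed on the same ring carbon without a ketone, setting out from 7 and returning at 16. Iridium-catalysed C–H borylation of 7 ([Ir(OMe)(cod)]2, 4,4'-di-tert-butyl-2,2'-bipyridine, B2pin2, THF, 80 °C) should functionalise each ring at C4, the only C–H with no ortho substituent, to give 2,2'-[(6-methylheptane-1,1-diyl)bis(3,5-dimethoxy-4,1-phenylene)]bis(4,4,5,5-tetramethyl-1,3,2-dioxaborolane) F1. Oxidation (H2O2, NaOH, THF–water, 0 °C) should give 4,4'-(6-methylheptane-1,1-diyl)bis(3,5-dimethoxyphenol) F2. Acid-catalysed annulation of F2 with 2-methylbut-3-en-2-ol (BF3·OEt2 cat., dioxane, rt; ortho C-prenylation, then closure on the phenol oxygen) should give 16, from which steps 10 and 11 follow.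

Step 6. What may go wrong: intermolecular acylation at the ring carbon that is ortho and para to methoxy outruns the five-membered closure at the carbon meta to both methoxy groups, and hot acid cleaves the diarylmethine bridge by ipso protonation and loss of the benzylic cation. Fallback: a blocking group, setting out from 12 and returning at 13. Bromination of 12 (NBS, MeCN, 0 °C) should go to the one activated carbon of each ring and give 3,3'-[(6-methylheptane-1,1-diyl)bis(5-bromo-2,4-dimethoxy-3,1-phenylene)]dipropanoic acid F3, in which the competing nucleophilic site is occupied and the ring is less basic. Cyclodehydration (polyphosphoric acid, 70 °C) should then give 5,5'-(6-methylheptane-1,1-diyl)bis(7-bromo-4,6-dimethoxyindan-1-one) F4. Hydrodebromination (H2, 10% Pd/C, Et3N, EtOAc, rt) should return 13.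

Step 11. What may go wrong: incomplete cleavage of the non-chelated C5 methyl ethers and, on forcing, Lewis-acid opening of the pyran ring with reclosure on the other phenolic oxygen, or scission of the bridge. Fallback: the methyl ethers are exchanged for benzyl ethers at the acid-robust indanone stage, so that the final unmasking is a neutral hydrogenolysis; it sets out from 13 and returns at 19. Treatment of 13 with BBr3 (CH2Cl2, −78 °C to rt), which has no pyran ring to lose and whose ketone para to the bridge carbon protects the bridge, should give 5,5'-(6-methylheptane-1,1-diyl)bis(4,6-dihydroxyindan-1-one) F5. Benzylation (benzyl bromide, K2CO3, DMF, 60 °C) should give 5,5'-(6-methylheptane-1,1-diyl)bis[4,6-bis(benzyloxy)indan-1-one] F6. Baeyer–Villiger oxidation as in step 7 should give 6,6'-(6-methylheptane-1,1-diyl)bis[5,7-bis(benzyloxy)-3,4-dihydro-2H-chromen-2-one] F7. MeMgBr as in step 8 should give 4,4'-(6-methylheptane-1,1-diyl)bis[3,5-bis(benzyloxy)-2-(3-hydroxy-3-methylbutyl)phenol] F8. Catalytic TsOH as in step 9 should give 6,6'-(6-methylheptane-1,1-diyl)bis[5,7-bis(benzyloxy)-2,2-dimethyl-3,4-dihydro-2H-chromene] F9. Acylation with the mixed anhydride of isobutyric acid ((CF3CO)2O, CH2Cl2, 0 °C to rt), which avoids Lewis acids that cleave benzyl ethers, should give 1,1'-{(6-methylheptane-1,1-diyl)bis[5,7-bis(benzyloxy)-2,2-dimethyl-3,4-dihydro-2H-chromene-6,8-diyl]}bis(2-methylpropan-1-one) F10. Hydrogenolysis (H2, 10% Pd/C, EtOAc, rt) should then give 19.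

**Further compounds**

F1 | step 7 | 2,2'-[(6-methylheptane-1,1-diyl)bis(3,5-dimethoxy-4,1-phenylene)]bis(4,4,5,5-tetramethyl-1,3,2-dioxaborolane) | CC(C)CCCCC(c1c(OC)cc(B2OC(C)(C)C(C)(C)O2)cc1OC)c1c(OC)cc(B2OC(C)(C)C(C)(C)O2)cc1OC
F2 | step 7 | 4,4'-(6-methylheptane-1,1-diyl)bis(3,5-dimethoxyphenol) | CC(C)CCCCC(c1c(OC)cc(O)cc1OC)c1c(OC)cc(O)cc1OC
F3 | step 6 | 3,3'-[(6-methylheptane-1,1-diyl)bis(5-bromo-2,4-dimethoxy-3,1-phenylene)]dipropanoic acid | CC(C)CCCCC(c1c(OC)c(Br)cc(CCC(=O)O)c1OC)c1c(OC)c(Br)cc(CCC(=O)O)c1OC
F4 | step 6 | 5,5'-(6-methylheptane-1,1-diyl)bis(7-bromo-4,6-dimethoxyindan-1-one) | CC(C)CCCCC(c1c(OC)c2CCC(=O)c2c(Br)c1OC)c1c(OC)c2CCC(=O)c2c(Br)c1OC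
F5 | step 11 | 5,5'-(6-methylheptane-1,1-diyl)bis(4,6-dihydroxyindan-1-one) | CC(C)CCCCC(c1c(O)c2CCC(=O)c2cc1O)c1c(O)c2CCC(=O)c2cc1O
F6 | step 11 | 5,5'-(6-methylheptane-1,1-diyl)bis[4,6-bis(benzyloxy)indan-1-one] | CC(C)CCCCC(c1c(OCc3ccccc3)c2CCC(=O)c2cc1OCc1ccccc1)c1c(OCc3ccccc3)c2CCC(=O)c2cc1OCc1ccccc1
F7 | step 11 | 6,6'-(6-methylheptane-1,1-diyl)bis[5,7-bis(benzyloxy)-3,4-dihydro-2H-chromen-2-one] | CC(C)CCCCC(c1c(OCc3ccccc3)c2CCC(=O)Oc2cc1OCc1ccccc1)c1c(OCc3ccccc3)c2CCC(=O)Oc2cc1OCc1ccccc1
F8 | step 11 | 4,4'-(6-methylheptane-1,1-diyl)bis[3,5-bis(benzyloxy)-2-(3-hydroxy-3-methylbutyl)phenol] | CC(C)CCCCC(c1c(OCc2ccccc2)c(CCC(C)(C)O)c(O)cc1OCc1ccccc1)c1c(OCc2ccccc2)c(CCC(C)(C)O)c(O)cc1OCc1ccccc1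
F9 | step 11 | 6,6'-(6-methylheptane-1,1-diyl)bis[5,7-bis(benzyloxy)-2,2-dimethyl-3,4-dihydro-2H-chromene] | CC(C)CCCCC(c1c(OCc3ccccc3)c2CCC(C)(C)Oc2cc1OCc1ccccc1)c1c(OCc3ccccc3)c2CCC(C)(C)Oc2cc1OCc1ccccc1
F10 | step 11 | 1,1'-{(6-methylheptane-1,1-diyl)bis[5,7-bis(benzyloxy)-2,2-dimethyl-3,4-dihydro-2H-chromene-6,8-diyl]}bis(2-methylpropan-1-one) | CC(C)CCCCC(c1c(OCc3ccccc3)c2CCC(C)(C)Oc2c(C(=O)C(C)C)c1OCc1ccccc1)c1c(OCc3ccccc3)c2CCC(C)(C)Oc2c(C(=O)C(C)C)c1OCc1ccccc1
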